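**Plan**

- Retrosynthetic cuts: the C1 and C4 carbonyls are traced back to methyl ethers (oxidative demethylation) and the C6 ether to a naphthol. Then the C8–C8a bond of ring A is cut, then C6–C7 (Claisen), and last C5–C6 (one-carbon homologation of an aldehyde).
- Enabling feature: C8 carries the aryl group and no oxygen, C6 carries oxygen, and C5 and C7 are CH. Ring A is therefore a chain C5H2–C6(=O)–C7H2–C8(=O)Ar on C4a of an arene whose free ortho carbon is C8a. Ring B (C1, C2, C4 oxygenated) is a masked 1,2,4-trimethoxybenzene.
- Forward order: ring B is bought as 2,4,5-trimethoxybenzaldehyde and homologated to the arylacetate. The chain is completed by Claisen union with 3,4-dimethoxyacetophenone. Ring A, the only ring formed, closes in acid. O-methylation and oxidation of ring B to the quinone finish the route.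
- Stereochemistry: the target has no stereocentre and no stable stereogenic axis, so nothing has to be controlled.

Key step: step 4

Assumption: the ketene dithioacetal S-oxide formed in step 1 is drawn as the E isomer and is racemic at sulfur; both elements are erased in step 2, so either isomer or a mixture serves.

**Step 1**
Reactants: 1 2,4,5-trimethoxybenzaldehyde; 2 methyl (methylsulfinyl)methyl sulfide (FAMSO)
Product: 3 (E)-1,2,4-trimethoxy-5-[2-(methylsulfinyl)-2-(methylsulfanyl)ethenyl]benzene
Conditions: 2 (1.5 equiv), Triton B (40% in MeOH, cat.), THF, reflux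
Reagents that add atoms: none
Why: Knoevenagel-type condensation, in which the carbanion of 2 (stabilised by sulfoxide and sulfide) adds to the aldehyde and the adduct loses water to the conjugated ketene dithioacetal S-oxide, a reaction established for methoxy-substituted benzaldehydes.

**Step 2**
Reactants: 3 (E)-1,2,4-trimethoxy-5-[2-(methylsulfinyl)-2-(methylsulfanyl)ethenyl]benzene
Product: 4 methyl 2-(2,4,5-trimethoxyphenyl)acetate
Conditions: anhydrous HCl in MeOH (ca. 2 M), 0 °C to rt
Reagents that add atoms: methanol, CO
Why: Acid alcoholysis of a ketene dithioacetal S-oxide (second half of the FAMSO arylacetic ester homologation): protonation at the benzylic carbon gives a sulfur-stabilised cation that takes up methanol, Pummerer-type loss of both sulfur groups as dimethyl disulfide leaves the methyl ester, and the aryl methyl ethers are inert to methanolic HCl.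

**Step 3**
Reactants: 5 1-(3,4-dimethoxyphenyl)ethan-1-one (3,4-dimethoxyacetophenone); 4 methyl 2-(2,4,5-trimethoxyphenyl)acetate
Product: 6 1-(3,4-dimethoxyphenyl)-4-(2,4,5-trimethoxyphenyl)butane-1,3-dione
Conditions: 5 (2 equiv), NaH (3 equiv), THF, 0 °C to reflux; slow addition of 4; then 1 M HCl
Reagents that add atoms: none
Why: Crossed Claisen condensation, in which the preformed sodium enolate of 5, kept in excess while 4 is added slowly, attacks the unhindered methyl ester and the product is drained off as its stabilised diketone enolate, which drives the equilibrium and limits self-condensation of the arylacetate.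

**Step 4**
Reactants: 6 1-(3,4-dimethoxyphenyl)-4-(2,4,5-trimethoxyphenyl)butane-1,3-dione
Product: 8 4-(3,4-dimethoxyphenyl)-5,6,8-trimethoxynaphthalen-2-ol, via hydroxy tetralone 7 (not isolated)
Conditions: TfOH (5 equiv), CH2Cl2 (0.02 M), 0 °C to rt, argon
Reagents that add atoms: none
Why: TfOH protonates the enolised diketone to a hydroxyallyl cation whose aryl-ketone terminus C8 is attacked by C8a, the only free ortho carbon of the trimethoxyarene, giving carbinol 7; loss of water across C7–C8 and enolisation of the C6 ketone then give the aromatic naphthol. The closest known reaction type is the acid-mediated cyclodehydration of benzyl 1,3-diketones to 4-substituted 2-naphthols, an intramolecular Friedel–Crafts hydroxyalkylation followed by dehydration (Bradsher-type). Ring A closes 6-exo-trig onto the protonated C8 carbonyl. The C8 carbinol centre of 7 is formed racemic and is erased by the dehydration, so no stereocentre is set. The step needs the C8–C8a bond alone to form, and the tether secures this: the other ortho carbon carries a methoxy group, attack on the C6 carbonyl would need a four-membered ring, and the dimethoxyphenyl ring is deactivated by its own carbonyl and could only close a five-membered ring, whereas C8a is activated by the ortho methoxy group at C1. Aromatisation makes the closure irreversible, and the non-sulfonating acid in dilute solution should spare the electron-rich rings.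

**Step 5**
Reactants: 8 4-(3,4-dimethoxyphenyl)-5,6,8-trimethoxynaphthalen-2-ol
Product: 9 8-(3,4-dimethoxyphenyl)-1,2,4,6-tetramethoxynaphthalene
Conditions: MeI, K2CO3, DMF, rt, argon
Reagents that add atoms: iodomethane, CI
Why: Williamson O-methylation of the naphtholate, chemoselective because the naphthol is the only acidic site, and it also removes the easily oxidised free phenol before the last step.

**Step 6**
Reactants: 9 8-(3,4-dimethoxyphenyl)-1,2,4,6-tetramethoxynaphthalene
Product: 10 8-(3,4-dimethoxyphenyl)-2,6-dimethoxynaphthalene-1,4-dione (target)
Conditions: (NH4)2Ce(NO3)6 (2.5 equiv), MeCN/H2O, 0 °C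
Reagents that add atoms: water, O
Why: Oxidative demethylation of a para-dimethoxyarene by tetravalent cerium, in which the trimethoxy ring B, the most electron-rich part, is oxidised to its radical cation, water adds at C1 and C4 and two methanol are lost to give the para-quinone with the C2 methoxy retained, while the anisole-type ring A and the veratrole ring lack a para-dioxygen pattern and should remain.

**Compound list**

1 | 2,4,5-trimethoxybenzaldehyde | COc1cc(OC)c(C=O)cc1OC | starting material
2 | methyl (methylsulfinyl)methyl sulfide (FAMSO, racemic at sulfur) | CSCS(C)=O | starting material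
3 | (E)-1,2,4-trimethoxy-5-[2-(methylsulfinyl)-2-(methylsulfanyl)ethenyl]benzene (racemic at sulfur) | COc1cc(OC)c(/C=C(\SC)S(C)=O)cc1OC | intermediate
4 | methyl 2-(2,4,5-trimethoxyphenyl)acetate | COC(=O)Cc1cc(OC)c(OC)cc1OC | intermediate
5 | 1-(3,4-dimethoxyphenyl)ethan-1-one | CC(=O)c1ccc(OC)c(OC)c1 | starting material
6 | 1-(3,4-dimethoxyphenyl)-4-(2,4,5-trimethoxyphenyl)butane-1,3-dione | COc1cc(OC)c(CC(=O)CC(=O)c2ccc(OC)c(OC)c2)cc1OC | intermediate
7 | 4-(3,4-dimethoxyphenyl)-4-hydroxy-5,6,8-trimethoxy-3,4-dihydronaphthalen-2(1H)-one (racemic hydroxy tetralone) | COc1cc(OC)c2c(c1OC)C(O)(c1ccc(OC)c(OC)c1)CC(=O)C2 | intermediate (not isolated)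
8 | 4-(3,4-dimethoxyphenyl)-5,6,8-trimethoxynaphthalen-2-ol | COc1cc(OC)c2cc(O)cc(-c3ccc(OC)c(OC)c3)c2c1OC | intermediate
9 | 8-(3,4-dimethoxyphenyl)-1,2,4,6-tetramethoxynaphthalene | COc1cc(OC)c2cc(OC)cc(-c3ccc(OC)c(OC)c3)c2c1OC | intermediate
10 | 8-(3,4-dimethoxyphenyl)-2,6-dimethoxynaphthalene-1,4-dione | COC1=CC(=O)c2cc(OC)cc(-c3ccc(OC)c(OC)c3)c2C1=O | target

Total step count: 6
Longest linear sequence: 6 steps (1 to 10); 5 enters at step 3 as a commercial material.

**Steps most likely to fail**

Step 3 (Claisen union). Proton transfer from the arylacetate to the ketone enolate, followed by self-condensation of the ester or aldol self-condensation of the ketone, may erode the crossed product. The fallback sets out from 4 and returns at 6. Ester 4 would be saponified (LiOH, THF/H2O, then acid) to 2-(2,4,5-trimethoxyphenyl)acetic acid F1. The acid would be converted with 1H-benzotriazole and SOCl2 in CH2Cl2 into 1-(1H-benzotriazol-1-yl)-2-(2,4,5-trimethoxyphenyl)ethan-1-one F2. Ketone 5 would then be C-acylated by this activated amide under soft enolisation (MgBr2·OEt2, i-Pr2NEt, CH2Cl2, rt). Under these conditions only the magnesium-bound ketone is deprotonated by the amine, and 6 is held as its magnesium chelate until acidic work-up.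

Step 4 (ring closure). Closure may stall because C8a has only one activating ortho methoxy group and the change of C8 to a tetrahedral carbinol builds strain against the C1 methoxy group; acid-induced retro-Claisen cleavage or intermolecular arylation could then take over. The fallback sets out from 4 and returns at 8; it forms the same C8–C8a bond through a linear alkyne carbon. Ester 4 would be converted (MeNH(OMe)·HCl, i-PrMgCl, THF, −20 °C) into N-methoxy-N-methyl-2-(2,4,5-trimethoxyphenyl)acetamide F3. Addition of the lithium acetylide of commercial 4-ethynyl-1,2-dimethoxybenzene (n-BuLi, THF, −78 °C) would give 4-(3,4-dimethoxyphenyl)-1-(2,4,5-trimethoxyphenyl)but-3-yn-2-one F4. A cationic complex of monovalent gold, Ph3PAuNTf2 (cat.), in CH2Cl2 at rt would then effect 6-endo-dig hydroarylation of the ynone by C8a, and tautomerisation of the resulting naphthalenone gives 8.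

Step 6 (quinone formation). Loss of the C2 instead of the C4 methyl group (ortho-quinone formation), oxidative coupling of the electron-rich ring A, or over-oxidation of the veratrole ring may compete with the desired demethylation. The fallback sets out from 9 and returns at 10. Anodic oxidation of 9 in methanolic KOH (Pt anode, undivided cell, 0 °C) would add methanol across C1 and C4 to give the quinone bisketal 8-(3,4-dimethoxyphenyl)-1,1,2,4,4,6-hexamethoxy-1,4-dihydronaphthalene F5. Mild hydrolysis (aqueous AcOH or dilute HCl in acetone, rt) would unveil the para-quinone 10. The ketal carbons are fixed at C1 and C4 by the 1,4-addition, so only the para-quinone can result.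

**Further compounds**

F1 | step 3 | 2-(2,4,5-trimethoxyphenyl)acetic acid | COc1cc(OC)c(CC(=O)O)cc1OC
F2 | step 3 | 1-(1H-benzotriazol-1-yl)-2-(2,4,5-trimethoxyphenyl)ethan-1-one | COc1cc(OC)c(CC(=O)n2nnc3ccccc32)cc1OC
F3 | step 4 | N-methoxy-N-methyl-2-(2,4,5-trimethoxyphenyl)acetamide | COc1cc(OC)c(CC(=O)N(C)OC)cc1OC
F4 | step 4 | 4-(3,4-dimethoxyphenyl)-1-(2,4,5-trimethoxyphenyl)but-3-yn-2-one | COc1cc(OC)c(CC(=O)C#Cc2ccc(OC)c(OC)c2)cc1OC
F5 | step 6 | 8-(3,4-dimethoxyphenyl)-1,1,2,4,4,6-hexamethoxy-1,4-dihydronaphthalene | COC1=CC(OC)(OC)c2cc(OC)cc(-c3ccc(OC)c(OC)c3)c2C1(OC)OC
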